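Assumption: the SMILES has no stereodescriptor and the molecule has no stereocentre and no hindered, stereogenic axis, so it is achiral and no stereocontrol is needed; the four starting materials below are taken as catalogue compounds.

Ring letters: C = central ring; F = chlorinated ring; B = the tetra-oxygenated ring of each arm; A = the O-linked and G = the C-linked trihydroxyphenyl ring of each arm. The two arms are identical. "TrO–" means the aryloxy group of phenol 7: 2,6-dimethoxy-3-(2,4,6-trimethoxyphenyl)-4-(2,4,6-trimethoxyphenoxy)phenoxy.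

**Retrosynthetic overview**
1. All 19 phenols are carried as methyl ethers and freed in the last step; no ring is built, all eight benzene rings are bought.
2. Ring F is joined last to the flanked oxygen of ring C by C–O coupling of a boronic acid with a hindered phenol.
3. Ring C comes from 2,6-difluoro-4-methoxybenzaldehyde: two C–O bonds by twofold SNAr with the trimer phenol (rings A, B, G), then CHO to OH.
4. The trimer phenol comes from the ring B quinone by a new reductive O-arylation with the ring A arylcopper reagent.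
5. The quinone comes from the B–G biaryl (oxidative phenol–arene coupling, then oxidative demethylation); joining order is B–G, then A, then C (both arms at once), then F.

**Route**

Step 1
Reactants: 1 3,4,5-trimethoxyphenol; 2 1,3,5-trimethoxybenzene
Product: 3 3,4,5-trimethoxy-2-(2,4,6-trimethoxyphenyl)phenol
Conditions: FeCl3 (10 mol%), t-BuOOt-Bu (1.5 equiv), 2 (3 equiv), HFIP, rt
Reagents that add atoms: none
Why: Oxidative phenol–arene cross-coupling (cross-dehydrogenative coupling), in which the easily oxidised phenol is attacked at its free ortho carbon (para is blocked) by the most nucleophilic arene available.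

Step 2
Reactants: 3 3,4,5-trimethoxy-2-(2,4,6-trimethoxyphenyl)phenol
Product: 4 2,6-dimethoxy-3-(2,4,6-trimethoxyphenyl)-1,4-benzoquinone
Conditions: PhI(OAc)2 (1.1 equiv), MeCN/H2O 2:1, 0 °C
Reagents that add atoms: water, O
Why: Hypervalent-iodine oxidative demethylation of a para-methoxyphenol to the para-quinone, which singles out the central oxygen of ring B from the two flanking methoxy groups.

Step 3
Reactants: 2 1,3,5-trimethoxybenzene; 4 2,6-dimethoxy-3-(2,4,6-trimethoxyphenyl)-1,4-benzoquinone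
Product: 7 2,6-dimethoxy-3-(2,4,6-trimethoxyphenyl)-4-(2,4,6-trimethoxyphenoxy)phenol, via 2,4,6-trimethoxyphenyllithium 5 (not isolated), via (2,4,6-trimethoxyphenyl)copper 6 (not isolated)
Conditions: 2 (1.3 equiv), n-BuLi, THF, 0 °C; CuBr·SMe2 (1.3 equiv), −40 °C; then 4, −78 to −20 °C; aq NH4Cl
Reagents that add atoms: none
Why: Proposed new method: quinone-driven reductive O-arylation, in which arylcopper 6 (monovalent copper) is oxidised by quinone 4 in an inner-sphere two-electron step to an aryl trivalent-copper hydroquinonate bound through O-4 (the more Lewis-basic, vinylogous-ester oxygen, open on its H-flanked side) while Li+ sits in the O-1/2,6-dimethoxy chelate pocket, and aromatisation-driven C–O reductive elimination then gives the 4-aryloxyphenoxide with O-1 left as the free phenol; the closest known reaction types are the Chan–Lam–Evans O-arylation (C–O reductive elimination from aryl trivalent-copper aryloxides) and the quinone-triggered oxidative C–N coupling of lithium amidocuprates, and conjugate addition or biaryl homocoupling should be slow because the quinone carbons are electron-rich or substituted and the aryl group is di-ortho-substituted.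

Step 4
Reactants: 7 2,6-dimethoxy-3-(2,4,6-trimethoxyphenyl)-4-(2,4,6-trimethoxyphenoxy)phenol (2.2 equiv); 8 2,6-difluoro-4-methoxybenzaldehyde
Product: 9 4-methoxy-2,6-bis(TrO)benzaldehyde
Conditions: Cs2CO3 (3 equiv), DMSO, 120 °C, argon
Reagents that add atoms: none
Why: Twofold nucleophilic aromatic substitution (SNAr) of the two fluorides ortho to the aldehyde, a reaction type that tolerates 2,6-disubstituted phenoxides far better than metal-catalysed couplings.

Step 5
Reactants: 9 4-methoxy-2,6-bis(TrO)benzaldehyde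
Product: 11 4-methoxy-2,6-bis(TrO)phenol, via aryl formate 10 (not isolated)
Conditions: mCPBA (1.3 equiv), CH2Cl2, 0 °C to rt; then K2CO3, MeOH, rt, argon
Reagents that add atoms: mCPBA, OOC(=O)c1cccc(Cl)c1
Why: Baeyer–Villiger (Dakin-type) oxidation of an electron-rich benzaldehyde with aryl migration, followed by methanolysis of the formate, which turns the SNAr activating group into the central oxygen of ring C.

Step 6
Reactants: 12 2-chloro-1,3-dimethoxybenzene
Product: 14 (4-chloro-3,5-dimethoxyphenyl)boronic acid, via pinacol boronate 13 (not isolated)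
Conditions: [Ir(cod)OMe]2 (1.5 mol%), 4,4'-di-tert-butyl-2,2'-bipyridine (3 mol%), B2pin2 (0.6 equiv), THF, 80 °C; then NaIO4, aq NH4OAc, acetone, rt
Reagents that add atoms: bis(pinacolato)diboron, CC1(C)OB(OC1(C)C)B1OC(C)(C)C(C)(C)O1; water, O
Why: Sterically controlled [Ir(cod)OMe]2-catalysed C–H borylation at the only C–H without an ortho substituent (C-5), followed by oxidative cleavage of the pinacol ester to the boronic acid.

Step 7
Reactants: 11 4-methoxy-2,6-bis(TrO)phenol; 14 (4-chloro-3,5-dimethoxyphenyl)boronic acid (3 equiv)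
Product: 15 2-(4-chloro-3,5-dimethoxyphenoxy)-5-methoxy-1,3-bis(TrO)benzene (the nonadeca-O-methyl ether of the target)
Conditions: Cu(OAc)2 (1.5 equiv), pyridine (5 equiv), 4 Å MS, CH2Cl2, dry air, rt, 48 h
Reagents that add atoms: none
Why: Chan–Lam–Evans O-arylation (transmetalation to a divalent-copper phenoxide, oxidation to trivalent copper, C–O reductive elimination), which is known to accept 2,6-disubstituted phenols when the boronic acid is unhindered and which leaves the C–Cl bond alone.

Step 8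
Reactants: 15 2-(4-chloro-3,5-dimethoxyphenoxy)-5-methoxy-1,3-bis(TrO)benzene
Product: 16 CNP0275555.0 (target)
Conditions: BBr3 (60 equiv), CH2Cl2, −78 °C to rt; ice-water; Sephadex LH-20 under argon
Reagents that add atoms: none
Why: Lewis-acid cleavage of all 19 aryl methyl ethers (BBr3 O-demethylation), which does not touch diaryl ether, biaryl or aryl chloride bonds.

**Compound list**
1 | 3,4,5-trimethoxyphenol | COc1cc(O)cc(OC)c1OC | starting material
2 | 1,3,5-trimethoxybenzene | COc1cc(OC)cc(OC)c1 | starting material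
3 | 3,4,5-trimethoxy-2-(2,4,6-trimethoxyphenyl)phenol | Oc1cc(OC)c(OC)c(OC)c1-c1c(OC)cc(OC)cc1OC | intermediate
4 | 2,6-dimethoxy-3-(2,4,6-trimethoxyphenyl)-1,4-benzoquinone | COC1=CC(=O)C(=C(OC)C1=O)c1c(OC)cc(OC)cc1OC | intermediate
5 | 2,4,6-trimethoxyphenyllithium | [Li]c1c(OC)cc(OC)cc1OC | intermediate
6 | (2,4,6-trimethoxyphenyl)copper | [Cu]c1c(OC)cc(OC)cc1OC | intermediate
7 | 2,6-dimethoxy-3-(2,4,6-trimethoxyphenyl)-4-(2,4,6-trimethoxyphenoxy)phenol (trimer phenol, rings A, B, G) | COc1cc(Oc2c(OC)cc(OC)cc2OC)c(c(OC)c1O)-c1c(OC)cc(OC)cc1OC | intermediate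
8 | 2,6-difluoro-4-methoxybenzaldehyde | COc1cc(F)c(C=O)c(F)c1 | starting material
9 | 4-methoxy-2,6-bis(TrO)benzaldehyde | COc1cc(Oc2c(OC)cc(Oc3c(OC)cc(OC)cc3OC)c(-c3c(OC)cc(OC)cc3OC)c2OC)c(C=O)c(Oc2c(OC)cc(Oc3c(OC)cc(OC)cc3OC)c(-c3c(OC)cc(OC)cc3OC)c2OC)c1 | intermediate
10 | 4-methoxy-2,6-bis(TrO)phenyl formate | COc1cc(Oc2c(OC)cc(Oc3c(OC)cc(OC)cc3OC)c(-c3c(OC)cc(OC)cc3OC)c2OC)c(OC=O)c(Oc2c(OC)cc(Oc3c(OC)cc(OC)cc3OC)c(-c3c(OC)cc(OC)cc3OC)c2OC)c1 | intermediate
11 | 4-methoxy-2,6-bis(TrO)phenol | COc1cc(Oc2c(OC)cc(Oc3c(OC)cc(OC)cc3OC)c(-c3c(OC)cc(OC)cc3OC)c2OC)c(O)c(Oc2c(OC)cc(Oc3c(OC)cc(OC)cc3OC)c(-c3c(OC)cc(OC)cc3OC)c2OC)c1 | intermediate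
12 | 2-chloro-1,3-dimethoxybenzene | COc1cccc(OC)c1Cl | starting material
13 | 2-(4-chloro-3,5-dimethoxyphenyl)-4,4,5,5-tetramethyl-1,3,2-dioxaborolane | COc1cc(B2OC(C)(C)C(C)(C)O2)cc(OC)c1Cl | intermediate
14 | (4-chloro-3,5-dimethoxyphenyl)boronic acid | COc1cc(B(O)O)cc(OC)c1Cl | intermediate
15 | 2-(4-chloro-3,5-dimethoxyphenoxy)-5-methoxy-1,3-bis(TrO)benzene | COc1cc(Oc2c(OC)cc(Oc3c(OC)cc(OC)cc3OC)c(-c3c(OC)cc(OC)cc3OC)c2OC)c(Oc2cc(OC)c(Cl)c(OC)c2)c(Oc2c(OC)cc(Oc3c(OC)cc(OC)cc3OC)c(-c3c(OC)cc(OC)cc3OC)c2OC)c1 | intermediate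
16 | CNP0275555.0 (achiral; 19 free phenols, one aryl chloride) | Oc1cc(O)c(Oc2cc(O)c(Oc3cc(O)cc(Oc4c(O)cc(Oc5c(O)cc(O)cc5O)c(-c5c(O)cc(O)cc5O)c4O)c3Oc3cc(O)c(Cl)c(O)c3)c(O)c2-c2c(O)cc(O)cc2O)c(O)c1 | target

**Step count and risks**
Total steps: 8. Longest linear sequence: 7 (steps 1, 2, 3, 4, 5, 7, 8); step 6 is a one-step side branch.

Steps most likely to fail:

Step 3 (the proposed new reductive O-arylation). It may give the wrong oxygen, plain reduction of the quinone, or biaryl homocoupling. The fallback sets out from 3 and comes back at 7, leaving out steps 2 and 3. CuI/picolinic acid-catalysed Ullmann coupling of 3 with commercial 2-iodo-1,3,5-trimethoxybenzene (K3PO4, DMSO, 90 °C) gives 1,2,3-trimethoxy-4-(2,4,6-trimethoxyphenyl)-5-(2,4,6-trimethoxyphenoxy)benzene F1. BCl3 (CH2Cl2, −20 °C) then removes only the central, out-of-plane methyl group of the 1,2,3-trimethoxy array, the known chelation-controlled mono-demethylation of 3,4,5-trimethoxyaryl units, which returns 7.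

Step 4 (twofold SNAr). The second fluoride is less activated, and the electron-rich phenoxide may decompose at 120 °C. The fallback sets out from 7 and comes back at 11, leaving out steps 4 and 5. Addition–elimination of 7 (2 equiv, Cs2CO3, MeCN, 0 °C, argon) on 2,6-dichloro-1,4-benzoquinone gives 2,6-bis(TrO)-1,4-benzoquinone F2. Na2S2O4 (EtOAc/H2O) reduces it to 2,6-bis(TrO)benzene-1,4-diol F3. MeI (1.05 equiv), K2CO3, acetone then methylates the unhindered and more acidic 4-OH to give 11.

Step 7 (Chan–Lam coupling on the doubly flanked phenol). It may stall, or the phenol may be oxidised. The fallback sets out from 14 (with 2 and 11) and comes back at 15. Iododeboronation of 14 (N-iodosuccinimide, MeCN) gives 2-chloro-5-iodo-1,3-dimethoxybenzene F4. One-pot mCPBA, TsOH·H2O, MeCN, then 2, gives (4-chloro-3,5-dimethoxyphenyl)(2,4,6-trimethoxyphenyl)iodonium tosylate F5. The potassium phenoxide of 11 (t-BuOK, THF/toluene, rt to 50 °C) then undergoes metal-free ligand coupling at hypervalent iodine, which transfers only the less electron-rich aryl group and is little affected by ortho substitution, to give 15.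

**Further compounds**
F1 | step 3 | 1,2,3-trimethoxy-4-(2,4,6-trimethoxyphenyl)-5-(2,4,6-trimethoxyphenoxy)benzene | COc1cc(Oc2c(OC)cc(OC)cc2OC)c(c(OC)c1OC)-c1c(OC)cc(OC)cc1OC
F2 | step 4 | 2,6-bis(TrO)-1,4-benzoquinone | O=C1C=C(Oc2c(OC)cc(Oc3c(OC)cc(OC)cc3OC)c(-c3c(OC)cc(OC)cc3OC)c2OC)C(=O)C(Oc2c(OC)cc(Oc3c(OC)cc(OC)cc3OC)c(-c3c(OC)cc(OC)cc3OC)c2OC)=C1
F3 | step 4 | 2,6-bis(TrO)benzene-1,4-diol | Oc1cc(Oc2c(OC)cc(Oc3c(OC)cc(OC)cc3OC)c(-c3c(OC)cc(OC)cc3OC)c2OC)c(O)c(Oc2c(OC)cc(Oc3c(OC)cc(OC)cc3OC)c(-c3c(OC)cc(OC)cc3OC)c2OC)c1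
F4 | step 7 | 2-chloro-5-iodo-1,3-dimethoxybenzene | COc1cc(I)cc(OC)c1Cl
F5 | step 7 | (4-chloro-3,5-dimethoxyphenyl)(2,4,6-trimethoxyphenyl)iodonium tosylate | COc1cc([I+]c2c(OC)cc(OC)cc2OC)cc(OC)c1Cl.Cc1ccc(S(=O)(=O)[O-])cc1
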